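## The problem

Compound 14 consists of two identical, fully substituted 1,4-benzoquinone rings joined through their C3 atoms by a saturated, unbranched fourteen-carbon chain. There is no stereocentre, so the difficulty is purely constitutional: each ring has carbonyls at C1 and C4, a free hydroxyl at C2, the chain at C3, a methyl ether at C5 and a methyl group at C6. Four ring oxygens of three kinds (carbonyl, free enol, methyl enol ether) must be placed correctly relative to two carbon substituents that sit para to each other. The molecule is symmetric about the chain midpoint, which invites two-directional work, but every reaction must then succeed twice in one molecule, so a moderately selective step is penalised twice. The finished rings are fragile: the 2-hydroxyquinone is a vinylogous acid and a redox-active acceptor, and the C5 methoxy group is a vinylogous ester that hydroxide, alkoxides and amines displace by addition–elimination. Strong base, carbanions and long exposure to aqueous acid are therefore excluded once the quinone exists, and the oxidation level is best raised last. The long chain also makes every intermediate waxy and poorly soluble in water, which matters for aqueous oxidants. The enabling feature lies in the ring carbons: the chain on C3 and the methyl on C6 are para and the C1 and C5 oxygens flank C6, so removing the C2 and C4 oxygens leaves a 2-methyl-5-alkylresorcinol, whose tetrahydro form, a 2-methyl-5-alkylcyclohexane-1,3-dione, is what an alk-4-en-3-one and a malonate give by Michael–Dieckmann annulation.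

## Retrosynthesis

**C2–O of each ring (14 to 13 to 12).** The C2 hydroxyl is removed first. Target 14 is an isomer of bis(epoxide) 13, which comes from bis(quinone) 12 by delivery of one oxygen to the C2=C3 edge. In 12 that edge is the only quinone double bond with a hydrogen and no donor; the C5=C6 edge is a tetrasubstituted vinylogous ester. Adding this oxygen late avoids carrying a tetra-oxygenated, hexasubstituted arene through the route. The forward steps must epoxidise without disturbing the methoxy group, then open the epoxide so that the oxygen stays on the carbon that bore hydrogen.

**C4=O of each ring (12 to 11).** Bis(quinone) 12 is the para-oxidation product of bis(phenol) 11, which carries a 3-methoxy-2-methylphenol unit at each chain end. The free hydroxyl of 11 becomes the C1 carbonyl and its para carbon, between the methoxy group and the chain, becomes C4. The distinction between one free OH and one OMe in 11 therefore fixes all four oxygen positions of the quinone. A free resorcinol or its dimethyl ether would leave the ether position undefined. The precursor is a stable phenol; the forward oxidation must go para and not to the single free ortho carbon.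

**Aromaticity and the O-methyl group (11 to 9 by way of 10).** Each ring of 11 is the dehydrogenated mono-enol ether of a symmetric 2-methylcyclohexane-1,3-dione, so 11 is traced to bis(dione) 9 through bis(enol ether) 10. Because the two carbonyls of each dione ring are equivalent, etherifying either gives the same compound. Monomethylation of a resorcinol would be statistical; here it is not. The forward reaction is a halogen-mediated aromatisation in the alcohol that supplies the methyl group, and it must stop at the monoether on both rings.

**C3–C4 and C5–C6 of each ring (9 to 4 and 5, the key disconnection).** Cutting these two bonds in both rings (target numbering) opens 9 to the linear bis(enone) 4 and two molecules of dimethyl malonate 5. The forward reaction passes through bis-Michael adduct 6, bis(keto ester) 7 and bis(keto acid) 8. This cut removes both rings and four skeletal bonds at once and leaves an acyclic C24 diketone. The chain and the methyl group end up para by construction, with no aromatic substitution to steer. The forward reaction needs conjugate addition of malonate to outrun self-condensation of the enone, and Claisen closure through the ethyl-side enolate, which is the only one that can form a six-membered ring.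

**C4=C5 and C20=C21 of the dienone (4 to 2 and 3).** Both enone double bonds are cut to hexadecanedial 2 and two molecules of the ketophosphonate 3. A crossed aldol condensation of 2 with an unsymmetrical four-carbon ketone would be ambiguous between its two α-positions; the phosphonate defines the enone regiochemistry. Alkene geometry is irrelevant because it is erased in the annulation.

**Oxidation level of the chain termini (2 to 1).** Dialdehyde 2 is the oxidation product of commercial diol 1, which supplies all sixteen carbons between and including the two ring C3 atoms.

## Roads not taken

**Alternative 1:** The chain would be cut at two internal alkenes (C3'=C4' and C11'=C12' of a diene version of the tether). Ring-opening cross-metathesis of cis-cyclooctene A1 with two molecules of the fully oxygenated arylbutene A2, using the second-generation Grubbs catalyst, would give the bis(aryl) diene A3. Hydrogenation over Pd/C would then saturate both alkenes and remove six benzyl ethers, and the resulting hydroxyhydroquinones would oxidise in air to 14.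
- Merits: the oxygen pattern is fixed unambiguously in A2 before coupling, and the endgame is two operations with no regiochemical question. In that respect it is better than the chosen plan, whose last four steps each carry a selectivity demand.
- Weak points: A2 is a hexasubstituted benzene that needs its own multistep synthesis, with one methyl ether distinguished from three benzyl ethers. The metathesis competes with ring-opening polymerisation of A1, homodimerisation of A2 and single capping. Products containing two or more C8 units differ from A3 only by eight methylenes and would be hard to remove.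
- Comparison: the chosen plan takes the chain length from one commercial C16 diol, so homologues cannot form, and it builds the rings from commodity reagents without protecting groups. This is what it sets against the cleaner endgame of Alternative 1.

**Alternative 2:** Each ring would be cut at C2–C3, C4–C5 and C1–C2. Heating the bis(siloxyalkyne) A4 with two equivalents of the cyclobutenone A5 would open each cyclobutenone to a vinylketene, add it across an alkyne, reopen the adduct to a dienylketene and close the benzene ring by 6π electrocyclisation, giving the bis(phenol) A6. Desilylation and air oxidation would give 14.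
- Merits: it is the most convergent option. All six ring substituents arrive in one thermal step, the siloxyalkyne polarisation dictates regiochemistry, and the three non-ether oxygens are delivered already differentiated. After the key step it is shorter than the chosen plan.
- Weak points: both partners are demanding. A4 needs a double ester-to-ynolate homologation and silylation and is hydrolytically sensitive. A5 needs regioselective monoreduction of an unsymmetrical cyclobutenedione, and its 4-siloxy substituent is an unusual pattern for this benzannulation. The reaction must also work twice in one molecule at high temperature.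
- Comparison: the chosen plan uses classical, scalable steps and stable intermediates. It concedes that its oxygenation is spread over four late steps instead of one.

**Alternative 3:** The chain would be cut at the two benzylic alkenes C1'=C2' and C13'=C14'. The bis-ylide from the bis(phosphonium) salt A7 and NaN(SiMe3)2 would condense with two molecules of the aryl aldehyde A8 to give the (Z,Z)-diene A9. Hydrogenation with debenzylation and air oxidation would finish the synthesis as in Alternative 1.
- Merits: the Wittig reaction is dependable, alkene geometry is irrelevant, and the chain length is fixed by a C12 salt, so there is no homologue problem. The key step is arguably more predictable than a double Michael–Dieckmann annulation.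
- Weak points: A8 has two ortho benzyloxy groups, which hinder and deactivate the carbonyl. Its preparation, a pentasubstituted benzaldehyde with one methyl ether among three benzyl ethers, would dominate the step count. Mass efficiency is poor for a C30 target.
- Comparison: the chosen plan reaches the complete ring skeleton in three steps from purchased materials. This is what it sets against the more predictable coupling of Alternative 3.

Key step: step 3

Remark on the chemistry: 9 is drawn as one enol tautomer of a rapidly equilibrating 1,3-dione. The stereocentres that appear in 6, 7, 8, 10 and 13 form without control as diastereomer mixtures, and all are gone before 14, which has none.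

Step 1
Reactants: 1 hexadecane-1,16-diol
Product: 2 hexadecanedial
Conditions: TEMPO (cat.), PhI(OAc)2, CH2Cl2, rt
Reagents that add atoms: none
Why: Nitroxyl-catalysed oxidation of primary alcohols with PhI(OAc)2 stops at the aldehyde in anhydrous CH2Cl2 and tolerates a slowly dissolving waxy diol; the dialdehyde should be used at once to avoid autoxidation.

Step 2
Reactants: 2 hexadecanedial; 3 diethyl (2-oxobutyl)phosphonate
Product: 4 (4E,20E)-tetracosa-4,20-diene-3,22-dione
Conditions: LiCl, iPr2NEt, MeCN–THF, rt
Reagents that add atoms: none
Why: Double Horner–Wadsworth–Emmons olefination under Masamune–Roush conditions; β-ketophosphonate anions give E-enones with unbranched aldehydes, and the mild amine base should avoid aldol self-condensation of 2. Any Z isomer is harmless because step 3 erases the geometry.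

Step 3
Reactants: 4 (4E,20E)-tetracosa-4,20-diene-3,22-dione; 5 dimethyl malonate
Product: 9 5,5'-(tetradecane-1,14-diyl)bis(3-hydroxy-2-methylcyclohex-2-en-1-one), via bis-Michael adduct 6 (not isolated), via bis(keto ester) 7 (not isolated), via bis(keto acid) 8 (not isolated)
Conditions: NaOMe, MeOH–THF, reflux (4 added to the preformed malonate anion); then aq. NaOH, reflux; then HCl to pH 1, reflux
Reagents that add atoms: none
Why: NaOMe generates the malonate anion, which adds to the β-carbon of each enone of 4 (the C3–C4 bond of each future ring, target numbering) to give 6; under the same reversible conditions the enolate on the ethyl side of each ketone attacks one malonate ester in a Claisen (Dieckmann) closure that forms the C5–C6 bond and expels methoxide, giving 7. The closest known reaction type is the malonate–enone Michael–Dieckmann annulation used for dimedone and for 5-alkylresorcinol precursors, here with an ethyl ketone and run at both chain ends. Each of the two rings closes in the same 6-exo-trig mode; the other enolisable ketone position could only close a four-membered ring, so ring size enforces the regiochemistry. Closure should be driven forward because 7 is deprotonated at its doubly activated positions, while intermolecular Claisen and retro-Michael pathways remain reversible and drain into 7. Aqueous NaOH then saponifies the remaining ester to 8, and acidification with heating decarboxylates the β-keto acid to the 2-methyl-1,3-dione 9. The stereocentres created in 6 to 8 (the chain-bearing carbon and its ester-bearing neighbour) are uncontrolled and need no control, since decarboxylation and enolisation leave 9 without a configurationally stable centre. The two termini are fourteen methylenes apart and should react independently; the selectivity needed is conjugate addition ahead of enone self-condensation, secured by having the soft malonate anion present in excess before 4 is introduced.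

Step 4
Reactants: 9 5,5'-(tetradecane-1,14-diyl)bis(3-hydroxy-2-methylcyclohex-2-en-1-one)
Product: 11 5,5'-(tetradecane-1,14-diyl)bis(3-methoxy-2-methylphenol), via bis(enol ether) 10 (not isolated)
Conditions: TsOH (cat.), MeOH, reflux; then I2, reflux
Reagents that add atoms: methanol, CO
Why: Iodine–methanol aromatisation of a cyclohexane-1,3-dione: acid-catalysed etherification gives the vinylogous ester 10, iodination at a ring methylene and loss of HI give a cyclohexadienone that tautomerises to the 3-methoxyphenol. Because each dione ring is symmetric, either carbonyl gives the same monoether; forming 10 before iodine is added should disfavour the second methanol incorporation that leads to a dimethyl ether.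

Step 5
Reactants: 11 5,5'-(tetradecane-1,14-diyl)bis(3-methoxy-2-methylphenol)
Product: 12 6,6'-(tetradecane-1,14-diyl)bis(2-methoxy-3-methylcyclohexa-2,5-diene-1,4-dione)
Conditions: (KSO3)2NO, KH2PO4, Aliquat 336, CH2Cl2–H2O, rt
Reagents that add atoms: potassium nitrosodisulfonate (KSO3)2NO, [K+].[K+].[O]N(S(=O)(=O)[O-])S(=O)(=O)[O-]
Why: Teuber oxidation: the nitroxyl radical abstracts the phenolic hydrogen, a second equivalent couples at the free para carbon, and loss of the imidodisulfonate gives the para-quinone, as known for 3-methoxy-5-alkylphenols. Phase transfer brings the water-soluble radical to the lipophilic bis(phenol).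

Step 6
Reactants: 12 6,6'-(tetradecane-1,14-diyl)bis(2-methoxy-3-methylcyclohexa-2,5-diene-1,4-dione)
Product: 13 1,1'-(tetradecane-1,14-diyl)bis(3-methoxy-4-methyl-7-oxabicyclo[4.1.0]hept-3-ene-2,5-dione)
Conditions: 30% H2O2, Na2CO3, THF–H2O, 0 °C, short reaction time; Na2S2O3 quench
Reagents that add atoms: hydrogen peroxide, OO
Why: Weitz–Scheffer nucleophilic epoxidation: hydroperoxide adds at C2 (target numbering), the only unsubstituted acceptor position and β to the more electrophilic C4 carbonyl, and the enolate closes the epoxide. The C5=C6 edge is a tetrasubstituted vinylogous ester and should stay untouched; each epoxide is necessarily cis-fused and its configuration is irrelevant.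

Step 7
Reactants: 13 1,1'-(tetradecane-1,14-diyl)bis(3-methoxy-4-methyl-7-oxabicyclo[4.1.0]hept-3-ene-2,5-dione)
Product: 14 3,3'-(tetradecane-1,14-diyl)bis(2-hydroxy-5-methoxy-6-methylcyclohexa-2,5-diene-1,4-dione)
Conditions: H2SO4–SiO2, CH2Cl2, 0 °C to rt
Reagents that add atoms: none
Why: Acid-promoted isomerisation of a 2,3-epoxy-1,4-dione that bears an epoxide hydrogen, the reaction type that turns 2-alkylnaphthoquinone oxides into 2-hydroxy-3-alkylnaphthoquinones. Enolisation of the C1 carbonyl toward C2–H cleaves the C3–O bond, so the oxygen stays on C2 next to the chain, and the vinylogous acid formed is the thermodynamic sink; the anhydrous supported acid is chosen to spare the C5 methyl ether.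

## Compound list

1 | hexadecane-1,16-diol | OCCCCCCCCCCCCCCCCO | starting material
2 | hexadecanedial | O=CCCCCCCCCCCCCCCC=O | intermediate
3 | diethyl (2-oxobutyl)phosphonate | CCC(=O)CP(=O)(OCC)OCC | starting material
4 | (4E,20E)-tetracosa-4,20-diene-3,22-dione | CCC(=O)/C=C/CCCCCCCCCCCCCC/C=C/C(=O)CC | intermediate
5 | dimethyl malonate | COC(=O)CC(=O)OC | starting material
6 | tetramethyl 2,2'-(3,22-dioxotetracosane-5,20-diyl)dimalonate (not isolated; diastereomer mixture, configuration undefined) | CCC(=O)CC(C(C(=O)OC)C(=O)OC)CCCCCCCCCCCCCCC(CC(=O)CC)C(C(=O)OC)C(=O)OC | intermediate
7 | dimethyl 6,6'-(tetradecane-1,14-diyl)bis(3-methyl-2,4-dioxocyclohexane-1-carboxylate) (not isolated; present as its sodium enolate, diastereomer mixture) | COC(=O)C1C(=O)C(C)C(=O)CC1CCCCCCCCCCCCCCC1CC(=O)C(C)C(=O)C1C(=O)OC | intermediate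
8 | 6,6'-(tetradecane-1,14-diyl)bis(3-methyl-2,4-dioxocyclohexane-1-carboxylic acid) (not isolated; diastereomer mixture) | OC(=O)C1C(=O)C(C)C(=O)CC1CCCCCCCCCCCCCCC1CC(=O)C(C)C(=O)C1C(=O)O | intermediate
9 | 5,5'-(tetradecane-1,14-diyl)bis(3-hydroxy-2-methylcyclohex-2-en-1-one) (enol tautomer of the bis(1,3-dione)) | CC1=C(O)CC(CCCCCCCCCCCCCCC2CC(O)=C(C)C(=O)C2)CC1=O | intermediate
10 | 5,5'-(tetradecane-1,14-diyl)bis(3-methoxy-2-methylcyclohex-2-en-1-one) (not isolated; C5 and C5' unassigned, diastereomer mixture) | CC1=C(OC)CC(CCCCCCCCCCCCCCC2CC(OC)=C(C)C(=O)C2)CC1=O | intermediate
11 | 5,5'-(tetradecane-1,14-diyl)bis(3-methoxy-2-methylphenol) | COc1cc(CCCCCCCCCCCCCCc2cc(O)c(C)c(OC)c2)cc(O)c1C | intermediate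
12 | 6,6'-(tetradecane-1,14-diyl)bis(2-methoxy-3-methylcyclohexa-2,5-diene-1,4-dione) | COC1=C(C)C(=O)C=C(CCCCCCCCCCCCCCC2=CC(=O)C(C)=C(OC)C2=O)C1=O | intermediate
13 | 1,1'-(tetradecane-1,14-diyl)bis(3-methoxy-4-methyl-7-oxabicyclo[4.1.0]hept-3-ene-2,5-dione) (cis-fused epoxides, racemic at each ring, diastereomer mixture) | COC1=C(C)C(=O)C2OC2(CCCCCCCCCCCCCCC23OC2C(=O)C(C)=C(OC)C3=O)C1=O | intermediate
14 | 3,3'-(tetradecane-1,14-diyl)bis(2-hydroxy-5-methoxy-6-methylcyclohexa-2,5-diene-1,4-dione) | COC1=C(C)C(=O)C(O)=C(CCCCCCCCCCCCCCC2=C(O)C(=O)C(C)=C(OC)C2=O)C1=O | target

## Step count and least certain steps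

Total steps: 7. Longest linear sequence: 7 steps (1 to 14); 3 and 5 are purchased.

**Step 3 (key step).** The main danger is self-condensation of the bis(enone) before malonate adds: intermolecular Michael addition of an ethyl-ketone enolate to a second enone, and γ-deprotonation with deconjugation. Because both ends must react, this would produce oligomers and material annulated at only one terminus.
Fallback: set out from 2. A double Horner–Wadsworth–Emmons reaction with trimethyl phosphonoacetate would give dimethyl (2E,18E)-icosa-2,18-dienedioate F1. Treatment with NaOMe and methyl 3-oxopentanoate would add the keto ester carbon to each β-carbon, giving dimethyl 3,18-bis(1-methoxy-1,3-dioxopentan-2-yl)icosanedioate F2 (not isolated). Its ethyl-ketone enolates would close onto the chain esters through the same six-membered Claisen mode. The ring is thus assembled from the other side, with an enoate acceptor that has no ketone enolate to self-condense. The product is bis(keto ester) 7, where the fallback rejoins the route for saponification and decarboxylation to 9.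

**Step 4.** Over-methylation is the likeliest failure: ketalisation of the vinylogous ester before aromatisation leads to a resorcinol dimethyl ether, and over two rings even modest leakage gives a hard-to-separate mixture. Reversible ring iodination of the electron-rich phenol could also hold back material.
Fallback: set out from 9 and isolate bis(enol ether) 10 after the acid-catalysed etherification alone. Kinetic deprotonation with LiN(iPr)2 at the ring methylene next to each carbonyl and trapping with PhSeCl would give 5,5'-(tetradecane-1,14-diyl)bis[3-methoxy-2-methyl-6-(phenylselanyl)cyclohex-2-en-1-one] F3. Oxidation with H2O2 would give the bis(selenoxide) 5,5'-(tetradecane-1,14-diyl)bis[3-methoxy-2-methyl-6-(phenylseleninyl)cyclohex-2-en-1-one] F4 (not isolated), which undergoes syn-elimination; the cross-conjugated dienone tautomerises to the phenol. The route is rejoined at 11 with the monoether fixed from the start.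

**Step 5.** Conversion may stall because the lipophilic bis(phenol) partitions poorly toward the aqueous radical oxidant, leaving half-oxidised material. Attack at the one free ortho carbon, leading to ortho-quinone-derived by-products, is the second risk.
Fallback: set out from 11 and change to a two-electron oxidation in homogeneous organic solution. PhI(OAc)2 in methanol (two equivalents per ring) would dearomatise each para-unsubstituted phenol to its quinone monoketal, 5,5'-(tetradecane-1,14-diyl)bis(3,4,4-trimethoxy-2-methylcyclohexa-2,5-dien-1-one) F5. Brief hydrolysis with dilute aqueous HCl in acetone would release the quinone and rejoin the route at 12.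

**Step 6.** Two base-driven processes could compete with epoxidation: displacement of the C5 methoxy group by hydroxide or hydroperoxide through addition–elimination, and premature opening of the new epoxide followed by peroxide degradation of the resulting hydroxyquinone anion.
Fallback: set out from 12 and avoid base altogether by Thiele–Winter acetoxylation (Ac2O, BF3·OEt2). Acetate would add at the only free ring carbon to give 3,3'-(tetradecane-1,14-diyl)bis(5-methoxy-6-methylbenzene-1,2,4-triyl) hexaacetate F6. Methanolysis with K2CO3 in degassed MeOH would give 3,3'-(tetradecane-1,14-diyl)bis(5-methoxy-6-methylbenzene-1,2,4-triol) F7 (not isolated), which oxidises on admission of air. This rejoins the route at 14 and also bypasses step 7.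

**Step 7.** Protic acid may hydrolyse or exchange the vinylogous-ester methyl ether, and a 1,2-acyl shift of the epoxy ketone (ring contraction) could compete with the desired enolisation.
Fallback: set out from 13 and open the epoxide from the carbanion side. DBU in CH2Cl2 would remove the epoxide hydrogen α to the C1 carbonyl, and the enolate would expel the epoxide oxygen from C3 (E1cB). Trapping the hydroxyquinone anion with Ac2O would give the neutral 3,3'-(tetradecane-1,14-diyl)bis(2-acetoxy-5-methoxy-6-methylcyclohexa-2,5-diene-1,4-dione) F8, which can be purified. Mild hydrolysis with aqueous NaHCO3 in THF followed by acidification would rejoin the route at 14.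

## Further compounds

F1 | step 3 | dimethyl (2E,18E)-icosa-2,18-dienedioate | COC(=O)/C=C/CCCCCCCCCCCCCC/C=C/C(=O)OC
F2 | step 3 | dimethyl 3,18-bis(1-methoxy-1,3-dioxopentan-2-yl)icosanedioate (diastereomer mixture) | COC(=O)CC(C(C(=O)OC)C(=O)CC)CCCCCCCCCCCCCCC(CC(=O)OC)C(C(=O)OC)C(=O)CC
F3 | step 4 | 5,5'-(tetradecane-1,14-diyl)bis[3-methoxy-2-methyl-6-(phenylselanyl)cyclohex-2-en-1-one] (diastereomer mixture) | CC1=C(OC)CC(CCCCCCCCCCCCCCC2CC(OC)=C(C)C(=O)C2[Se]c2ccccc2)C([Se]c2ccccc2)C1=O
F4 | step 4 | 5,5'-(tetradecane-1,14-diyl)bis[3-methoxy-2-methyl-6-(phenylseleninyl)cyclohex-2-en-1-one] (diastereomer mixture) | CC1=C(OC)CC(CCCCCCCCCCCCCCC2CC(OC)=C(C)C(=O)C2[Se](=O)c2ccccc2)C([Se](=O)c2ccccc2)C1=O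
F5 | step 5 | 5,5'-(tetradecane-1,14-diyl)bis(3,4,4-trimethoxy-2-methylcyclohexa-2,5-dien-1-one) | COC1=C(C)C(=O)C=C(CCCCCCCCCCCCCCC2=CC(=O)C(C)=C(OC)C2(OC)OC)C1(OC)OC
F6 | step 6 | 3,3'-(tetradecane-1,14-diyl)bis(5-methoxy-6-methylbenzene-1,2,4-triyl) hexaacetate | COc1c(C)c(OC(C)=O)c(OC(C)=O)c(CCCCCCCCCCCCCCc2c(OC(C)=O)c(OC(C)=O)c(C)c(OC)c2OC(C)=O)c1OC(C)=O
F7 | step 6 | 3,3'-(tetradecane-1,14-diyl)bis(5-methoxy-6-methylbenzene-1,2,4-triol) | COc1c(C)c(O)c(O)c(CCCCCCCCCCCCCCc2c(O)c(O)c(C)c(OC)c2O)c1O
F8 | step 7 | 3,3'-(tetradecane-1,14-diyl)bis(2-acetoxy-5-methoxy-6-methylcyclohexa-2,5-diene-1,4-dione) | COC1=C(C)C(=O)C(OC(C)=O)=C(CCCCCCCCCCCCCCC2=C(OC(C)=O)C(=O)C(C)=C(OC)C2=O)C1=O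
A1 | alternative 1 | cis-cyclooctene | C1CC/C=C\CCC1
A2 | alternative 1 | 1,2,4-tris(benzyloxy)-3-(but-3-en-1-yl)-5-methoxy-6-methylbenzene | COc1c(C)c(OCc2ccccc2)c(OCc2ccccc2)c(CCC=C)c1OCc1ccccc1
A3 | alternative 1 | (3E,11E)-1,14-bis[2,3,6-tris(benzyloxy)-5-methoxy-4-methylphenyl]tetradeca-3,11-diene | COc1c(C)c(OCc2ccccc2)c(OCc2ccccc2)c(CC/C=C/CCCCCC/C=C/CCc2c(OCc3ccccc3)c(OCc3ccccc3)c(C)c(OC)c2OCc2ccccc2)c1OCc1ccccc1
A4 | alternative 2 | 1,18-bis(triisopropylsilyloxy)octadeca-1,17-diyne | CC(C)[Si](OC#CCCCCCCCCCCCCCCC#CO[Si](C(C)C)(C(C)C)C(C)C)(C(C)C)C(C)C
A5 | alternative 2 | 4-(tert-butyldimethylsilyloxy)-2-methoxy-3-methylcyclobut-2-en-1-one (racemic) | COC1=C(C)C(O[Si](C)(C)C(C)(C)C)C1=O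
A6 | alternative 2 | 2,2'-(tetradecane-1,14-diyl)bis[6-(tert-butyldimethylsilyloxy)-4-methoxy-5-methyl-3-(triisopropylsilyloxy)phenol] | COc1c(C)c(O[Si](C)(C)C(C)(C)C)c(O)c(CCCCCCCCCCCCCCc2c(O)c(O[Si](C)(C)C(C)(C)C)c(C)c(OC)c2O[Si](C(C)C)(C(C)C)C(C)C)c1O[Si](C(C)C)(C(C)C)C(C)C
A7 | alternative 3 | dodecane-1,12-diylbis(triphenylphosphonium) dibromide | [Br-].[Br-].C(CCCCCCCCCCC[P+](c1ccccc1)(c1ccccc1)c1ccccc1)[P+](c1ccccc1)(c1ccccc1)c1ccccc1
A8 | alternative 3 | 2,3,6-tris(benzyloxy)-5-methoxy-4-methylbenzaldehyde | COc1c(C)c(OCc2ccccc2)c(OCc2ccccc2)c(C=O)c1OCc1ccccc1
A9 | alternative 3 | (1Z,13Z)-1,14-bis[2,3,6-tris(benzyloxy)-5-methoxy-4-methylphenyl]tetradeca-1,13-diene | COc1c(C)c(OCc2ccccc2)c(OCc2ccccc2)c(/C=C\CCCCCCCCCC/C=C\c2c(OCc3ccccc3)c(OCc3ccccc3)c(C)c(OC)c2OCc2ccccc2)c1OCc1ccccc1
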